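Ring B of the drimane core is cut across two opposite bonds, the ring-fusion bond C5–C10 and the olefin C7=C8, leaving the three-carbon halves C5–C6–C7 and C8–C9–C10. With C9 (the carbon that later carries the aryloxymethyl arm) as a ketone, C10 and C8 are both nucleophilic; an enal supplies C5 and C7 as electrophiles. An acyclic diketo-enal, whose single stereocentre is erased on enolisation, therefore closes ring A by Michael addition (C5–C10) and ring B by aldol condensation (C7=C8) in one chiral-amine-catalysed operation that sets C5 and C10. The C9 oxygen is then exchanged for the C11 arm by reductive olefin transposition and a formaldehyde ene reaction.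

Key step: step 5

Remark on numbering: carbons are numbered as in drimane; ring A is C1–C5 plus C10 (acetoxy on C3, gem-dimethyl on C4), ring B is C5–C10 (methyl C12 on C8), C11 is the OCH2 carbon on C9, and the angular methyl sits on C10.

Remark on configuration: the target is read as 3S, 5R, 9R, 10S, i.e. a trans-decalin with the 3-acetoxy group equatorial (β) and the C11 arm on C9 trans to the C10 methyl (α, H-9 β); the route is planned for this array.

Step 1
Reactants: 1 1-bromo-3-methylbut-2-ene; 2 prop-2-enal (acrolein)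
Product: 3 rac-4,4-dimethylhexa-1,5-dien-3-ol
Conditions: Zn dust, sat. aq. NH4Cl/THF, 0 °C → rt
Reagents that add atoms: none
Why: Barbier allylation, in which the allylzinc species formed in situ adds 1,2 to the aldehyde through its γ-carbon (six-membered transition state), so the carbinol sits next to a quaternary carbon that carries both methyl groups (future C4) and a vinyl group; the racemic carbinol centre is removed in step 2.

Step 2
Reactants: 3 rac-4,4-dimethylhexa-1,5-dien-3-ol
Product: 4 4,4-dimethylhexa-1,5-dien-3-one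
Conditions: Dess–Martin periodinane, NaHCO3, CH2Cl2, 0 °C → rt
Reagents that add atoms: none
Why: Dess–Martin oxidation of the secondary allylic alcohol under buffered, non-basic conditions should give the vinyl ketone without conjugate addition, and the quaternary α-carbon prevents migration of the isolated olefin.

Step 3
Reactants: 4 4,4-dimethylhexa-1,5-dien-3-one; 5 pentan-3-one
Product: 6 rac-3,3,7-trimethyldec-1-ene-4,8-dione
Conditions: 5 (10 equiv, neat), pyrrolidine (20 mol%), AcOH (20 mol%), 0 °C → rt
Reagents that add atoms: none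
Why: Amine-catalysed Michael addition (Stork enamine alkylation in catalytic form), in which the enamine of 5 adds once to the unsubstituted vinyl ketone terminus, the excess of 5 suppresses double alkylation, and the tert-alkyl ketone formed is too hindered for Robinson-type aldol closure; the new stereocentre is racemic and is erased in step 5.

Step 4
Reactants: 6 rac-3,3,7-trimethyldec-1-ene-4,8-dione; 7 (2E)-but-2-enal (crotonaldehyde)
Product: 8 rac-(2E)-4,4,8-trimethyl-5,9-dioxoundec-2-enal
Conditions: 7 (5 equiv), second-generation Hoveyda–Grubbs catalyst [RuCl2(SIMes)(=CH-C6H4-2-OiPr)] (5 mol%), CH2Cl2, 40 °C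
Reagents that add atoms: none
Why: Olefin cross-metathesis, in which the vinyl group on a quaternary carbon does not homodimerise and couples with the excess electron-poor partner to give the thermodynamically favoured (E)-enal; both ketones are tolerated.

Step 5
Reactants: 8 rac-(2E)-4,4,8-trimethyl-5,9-dioxoundec-2-enal
Product: 10 (4aS,8aS)-2,5,5,8a-tetramethyl-4a,5,8,8a-tetrahydronaphthalene-1,6(4H,7H)-dione (3,9-dioxo-11-nordrim-7-ene), via Michael adduct 9 (not isolated)
Conditions: (S)-2-[diphenyl(trimethylsilyloxy)methyl]pyrrolidine (20 mol%), PhCO2H (20 mol%), PhMe, 60 °C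
Reagents that add atoms: none
Why: The amine condenses with the aldehyde to an (E)-iminium ion whose β-carbon C5 is attacked by C10 of the more substituted enol of the C9 ketone (Michael addition, 6-(enolexo)-exo-trig, ring A); the aldehyde so formed, again activated by the amine, then condenses with the α′-methylene C8 of the same ketone (aldol/Mannich condensation, 6-(enolendo)-exo-trig, ring B) and eliminates to the C7=C8 enone. The closest known reaction type is the diarylprolinol-silyl-ether-catalysed Michael/aldol condensation of ketone donors with enals to cyclohexenones (organocatalytic Robinson-type α,α′-annulation). C5 is controlled by the catalyst: the CPh2(OSiMe3) group shields one face of the s-trans (E)-iminium ion, so C10 should add to the opposite face and give the 4aS centre of 10 (C5 of the target, H α). C10 is controlled by the chair-like transition state of ring A, in which the iminium-bearing vinyl group on C5 and the enol carbon C9 on C10 are both pseudo-equatorial and synclinal and only the C10 methyl is pseudo-axial, which should give the trans ring fusion (8aS); the labile stereocentre of 8 is lost on enolisation, so both enantiomers converge. The step needs C-alkylation through the more substituted α-carbon without competing condensations: attack through C8 would need an eight-membered ring, the enal has no γ-hydrogen (C4 is quaternary) so no dienamine can form, and the neopentyl-type C3 ketone is too hindered to serve as an aldol acceptor.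

Step 6
Reactants: 10 (4aS,8aS)-2,5,5,8a-tetramethyl-4a,5,8,8a-tetrahydronaphthalene-1,6(4H,7H)-dione
Product: 11 (4aS,6S,8aS)-6-hydroxy-2,5,5,8a-tetramethyl-4a,5,6,7,8,8a-hexahydronaphthalen-1(4H)-one
Conditions: NaBH4 (0.5 equiv), MeOH, −20 °C
Reagents that add atoms: none
Why: Chemoselective borohydride reduction, in which the saturated C3 ketone should react faster than the conjugated C9 enone carbonyl flanked by C10 and the methyl-bearing C8, and axial hydride delivery from the α-face should give the equatorial 3β-alcohol (3S), as is usual for 4,4-dimethyl-3-oxodecalins.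

Step 7
Reactants: 11 (4aS,6S,8aS)-6-hydroxy-2,5,5,8a-tetramethyl-4a,5,6,7,8,8a-hexahydronaphthalen-1(4H)-one
Product: 12 N′-[(4aR,6S,8aS)-6-hydroxy-2,5,5,8a-tetramethyl-4a,5,6,7,8,8a-hexahydronaphthalen-1(4H)-ylidene]-4-methylbenzenesulfonohydrazide (tosylhydrazone at C9, C=N geometry not defined)
Conditions: TsNHNH2 (1.5 equiv), TsOH (cat.), EtOH, 80 °C
Reagents that add atoms: 4-methylbenzenesulfonohydrazide, Cc1ccc(cc1)S(=O)(=O)NN
Why: Acid-catalysed condensation of the sulfonylhydrazide with the only remaining carbonyl group should give the α,β-unsaturated tosylhydrazone; no stereocentre is touched.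

Step 8
Reactants: 12 tosylhydrazone of 11
Product: 14 (2S,4aR,8aR)-1,1,4a,6-tetramethyl-1,2,3,4,4a,7,8,8a-octahydronaphthalen-2-ol (11-nordrim-8-en-3β-ol), via allylic diazene 13 (not isolated)
Conditions: catecholborane (3 equiv), CHCl3, 0 °C → rt; then NaOAc·3H2O, 60 °C
Reagents that add atoms: none
Why: Reductive 1,3-transposition of an α,β-unsaturated tosylhydrazone, in which hydride adds to the C=N carbon (C9), loss of sulfinate gives the allylic diazene, and its retro-ene loss of N2 delivers hydrogen to C7 and moves the olefin regiospecifically to C8=C9, leaving C9 as a vinylic CH.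

Step 9
Reactants: 14 (2S,4aR,8aR)-1,1,4a,6-tetramethyl-1,2,3,4,4a,7,8,8a-octahydronaphthalen-2-ol
Product: 15 (2S,4aS,5R,8aR)-5-(hydroxymethyl)-1,1,4a,6-tetramethyl-1,2,3,4,4a,5,8,8a-octahydronaphthalen-2-ol (9-epi-drim-7-ene-3β,11-diol)
Conditions: (CH2O)n (3 equiv), Me2AlCl (3.5 equiv), CH2Cl2, −78 → 0 °C
Reagents that add atoms: formaldehyde (from paraformaldehyde), C=O
Why: Lewis-acid-promoted carbonyl-ene reaction, in which the Me2AlCl–formaldehyde complex should bond to the less substituted olefin carbon C9 from the α-face (anti to the axial C10 methyl) while the pseudo-axial α-hydrogen on C7 is transferred to oxygen in the same suprafacial event, so the olefin returns to C7=C8 and C9 becomes R with CH2OH trans to the C10 methyl.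

Step 10
Reactants: 15 (2S,4aS,5R,8aR)-5-(hydroxymethyl)-1,1,4a,6-tetramethyl-1,2,3,4,4a,5,8,8a-octahydronaphthalen-2-ol; 16 7-hydroxy-6,8-dimethoxy-2H-chromen-2-one (isofraxidin)
Product: 17 7-{[(1R,4aR,6S,8aS)-6-hydroxy-2,5,5,8a-tetramethyl-1,4,4a,5,6,7,8,8a-octahydronaphthalen-1-yl]methoxy}-6,8-dimethoxy-2H-chromen-2-one
Conditions: 16 (1.2 equiv), PPh3, DIAD, THF, 0 °C → rt
Reagents that add atoms: none
Why: Mitsunobu etherification, in which the primary C11 hydroxyl is activated as its alkoxyphosphonium salt and displaced by the acidic 7-hydroxyl of the coumarin, while the hindered secondary 3β-hydroxyl next to the gem-dimethyl group should stay untouched; no stereocentre is involved.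

Step 11
Reactants: 17 7-{[(1R,4aR,6S,8aS)-6-hydroxy-2,5,5,8a-tetramethyl-1,4,4a,5,6,7,8,8a-octahydronaphthalen-1-yl]methoxy}-6,8-dimethoxy-2H-chromen-2-one
Product: 18 [(2S,4aS,5R,8aR)-5-{[(6,8-dimethoxy-2-oxo-2H-chromen-7-yl)oxy]methyl}-1,1,4a,6-tetramethyl-1,2,3,4,4a,5,8,8a-octahydronaphthalen-2-yl] acetate (target)
Conditions: Ac2O, DMAP (cat.), pyridine, rt
Reagents that add atoms: acetic anhydride, CC(=O)OC(C)=O
Why: DMAP-catalysed acylation of the equatorial 3β-alcohol with retention of configuration; the coumarin lactone and the aryl ether are inert under these conditions.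

Compound list
1 | 1-bromo-3-methylbut-2-ene (prenyl bromide) | CC(C)=CCBr | starting material
2 | prop-2-enal (acrolein) | C=CC=O | starting material
3 | rac-4,4-dimethylhexa-1,5-dien-3-ol | C=CC(O)C(C)(C)C=C | intermediate
4 | 4,4-dimethylhexa-1,5-dien-3-one | C=CC(=O)C(C)(C)C=C | intermediate
5 | pentan-3-one | CCC(=O)CC | starting material
6 | rac-3,3,7-trimethyldec-1-ene-4,8-dione | C=CC(C)(C)C(=O)CCC(C)C(=O)CC | intermediate
7 | (2E)-but-2-enal (crotonaldehyde) | C/C=C/C=O | starting material
8 | rac-(2E)-4,4,8-trimethyl-5,9-dioxoundec-2-enal | O=C/C=C/C(C)(C)C(=O)CCC(C)C(=O)CC | intermediate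
9 | 2-[(1S,6S)-2,2,6-trimethyl-3-oxo-6-propanoylcyclohexyl]acetaldehyde (Michael adduct, ring A closed) | O=CC[C@H]1C(C)(C)C(=O)CC[C@]1(C)C(=O)CC | intermediate (not isolated)
10 | (4aS,8aS)-2,5,5,8a-tetramethyl-4a,5,8,8a-tetrahydronaphthalene-1,6(4H,7H)-dione | O=C1C(C)=CC[C@H]2C(C)(C)C(=O)CC[C@]12C | intermediate
11 | (4aS,6S,8aS)-6-hydroxy-2,5,5,8a-tetramethyl-4a,5,6,7,8,8a-hexahydronaphthalen-1(4H)-one | O=C1C(C)=CC[C@H]2C(C)(C)[C@@H](O)CC[C@]12C | intermediate
12 | N′-[(4aR,6S,8aS)-6-hydroxy-2,5,5,8a-tetramethyl-4a,5,6,7,8,8a-hexahydronaphthalen-1(4H)-ylidene]-4-methylbenzenesulfonohydrazide | Cc1ccc(cc1)S(=O)(=O)NN=C1C(C)=CC[C@H]2C(C)(C)[C@@H](O)CC[C@]12C | intermediate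
13 | allylic diazene: 11-nordrim-7-en-3β-ol carrying N=NH on C9 (C9 epimers) | N=NC1C(C)=CC[C@H]2C(C)(C)[C@@H](O)CC[C@]12C | intermediate (not isolated)
14 | (2S,4aR,8aR)-1,1,4a,6-tetramethyl-1,2,3,4,4a,7,8,8a-octahydronaphthalen-2-ol | C1=C(C)CC[C@H]2C(C)(C)[C@@H](O)CC[C@]12C | intermediate
15 | (2S,4aS,5R,8aR)-5-(hydroxymethyl)-1,1,4a,6-tetramethyl-1,2,3,4,4a,5,8,8a-octahydronaphthalen-2-ol | OC[C@@H]1C(C)=CC[C@H]2C(C)(C)[C@@H](O)CC[C@]12C | intermediate
16 | 7-hydroxy-6,8-dimethoxy-2H-chromen-2-one (isofraxidin) | COc1cc2ccc(=O)oc2c(OC)c1O | starting material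
17 | 7-{[(1R,4aR,6S,8aS)-6-hydroxy-2,5,5,8a-tetramethyl-1,4,4a,5,6,7,8,8a-octahydronaphthalen-1-yl]methoxy}-6,8-dimethoxy-2H-chromen-2-one | COc1cc2ccc(=O)oc2c(OC)c1OC[C@@H]1C(C)=CC[C@H]2C(C)(C)[C@@H](O)CC[C@]12C | intermediate
18 | [(2S,4aS,5R,8aR)-5-{[(6,8-dimethoxy-2-oxo-2H-chromen-7-yl)oxy]methyl}-1,1,4a,6-tetramethyl-1,2,3,4,4a,5,8,8a-octahydronaphthalen-2-yl] acetate | COc1cc2ccc(=O)oc2c(OC)c1OC[C@@H]1C(C)=CC[C@H]2C(C)(C)[C@@H](OC(C)=O)CC[C@]12C | target

Total step count: 11. Longest linear sequence: 11 steps (1 → 18); isofraxidin 16 is used as purchased.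

Steps most likely to fail

Step 5. The ketone enol is a weak nucleophile and may add too slowly to the hindered iminium ion, or the bulky chiral amine may fail to turn over, so that enantiocontrol and control of the ring fusion are eroded. The fallback sets out from 8 and returns at 11. Compound 8 is cyclised with stoichiometric pyrrolidine and AcOH (PhMe, 80 °C), the classical amine-mediated Michael/aldol condensation through the unhindered enamine/iminium pair, which should give the racemic trans-fused enedione F1. Reduction with NaBH4 as in step 6 should give the racemic 3β-alcohol F2. Esterification with (S)-2-methoxy-2-phenylacetic acid (DCC, DMAP) should give two diastereomeric esters, the ester of the (2S,4aS,8aS)-alcohol F3 and the ester of its enantiomer F4, to be separated by chromatography. Saponification of F3 (LiOH, THF/H2O) should return 11.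

Step 9. Hydrogen may be transferred from the C8 methyl group instead of from C7 (poor regioselectivity of the hydrogen transfer in the ene step), which would leave an exocyclic olefin. The fallback sets out from 14 and returns at 15. Allylic oxidation of 14 with SeO2 (cat.) and t-BuOOH in CH2Cl2 should give the 7α-allylic alcohol (2S,4aR,7R,8aR)-1,1,4a,6-tetramethyl-1,2,3,4,4a,7,8,8a-octahydronaphthalene-2,7-diol F5, by an ene reaction at C9 from the α-face followed by a [2,3]-shift. Heating with N,N-dimethylformamide dimethyl acetal (xylene, 140 °C) should transfer one carbon suprafacially from the 7α-oxygen to C9 by [2,3]-sigmatropic rearrangement of the alkoxy(amino)carbene (Büchi rearrangement), giving the 9α-carboxamide F6 with the olefin fixed at C7=C8. Reduction of the amide with LiBHEt3 (THF, 0 °C → rt) should then give diol 15.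

Step 7. Condensation at the C9 carbonyl, flanked by the quaternary C10 and the methyl-bearing C8, may stall, or the hydrazide may add in conjugate fashion instead. The fallback sets out from 11 and returns at 14. Conjugate reduction of 11 with LiBH(s-Bu)3 (THF, −78 °C) and trapping of the C9 enolate with PhNTf2 should give the enol triflate F7. Hydrogenolysis of the triflate with Pd(OAc)2, PPh3, HCO2H and Bu3N (DMF, 60 °C) should give alkene 14 without a hydrazone.

Further compounds
F1 | step 5 | rac-(4aS,8aS)-2,5,5,8a-tetramethyl-4a,5,8,8a-tetrahydronaphthalene-1,6(4H,7H)-dione (racemate of 10) | O=C1C(C)=CC[C@H]2C(C)(C)C(=O)CC[C@]12C.O=C1C(C)=CC[C@@H]2C(C)(C)C(=O)CC[C@@]12C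
F2 | step 5 | rac-(4aS,6S,8aS)-6-hydroxy-2,5,5,8a-tetramethyl-4a,5,6,7,8,8a-hexahydronaphthalen-1(4H)-one (racemate of 11) | O=C1C(C)=CC[C@H]2C(C)(C)[C@@H](O)CC[C@]12C.O=C1C(C)=CC[C@@H]2C(C)(C)[C@H](O)CC[C@@]12C
F3 | step 5 | [(2S,4aS,8aS)-1,1,4a,6-tetramethyl-5-oxo-1,2,3,4,4a,5,8,8a-octahydronaphthalen-2-yl] (2S)-2-methoxy-2-phenylacetate | O=C1C(C)=CC[C@H]2C(C)(C)[C@@H](OC(=O)[C@@H](OC)c3ccccc3)CC[C@]12C
F4 | step 5 | [(2R,4aR,8aR)-1,1,4a,6-tetramethyl-5-oxo-1,2,3,4,4a,5,8,8a-octahydronaphthalen-2-yl] (2S)-2-methoxy-2-phenylacetate | O=C1C(C)=CC[C@@H]2C(C)(C)[C@H](OC(=O)[C@@H](OC)c3ccccc3)CC[C@@]12C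
F5 | step 9 | (2S,4aR,7R,8aR)-1,1,4a,6-tetramethyl-1,2,3,4,4a,7,8,8a-octahydronaphthalene-2,7-diol | C1=C(C)[C@H](O)C[C@H]2C(C)(C)[C@@H](O)CC[C@]12C
F6 | step 9 | (1R,4aR,6S,8aS)-6-hydroxy-N,N,2,5,5,8a-hexamethyl-1,4,4a,5,6,7,8,8a-octahydronaphthalene-1-carboxamide | CN(C)C(=O)[C@@H]1C(C)=CC[C@H]2C(C)(C)[C@@H](O)CC[C@]12C
F7 | step 7 | (4aS,6S,8aS)-6-hydroxy-2,5,5,8a-tetramethyl-3,4,4a,5,6,7,8,8a-octahydronaphthalen-1-yl trifluoromethanesulfonate | O=S(=O)(OC1=C(C)CC[C@H]2C(C)(C)[C@@H](O)CC[C@]12C)C(F)(F)F
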